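**Plan**

Locants used throughout (bicyclo[3.2.1]octane): C1 = bridgehead between the two C=O, C2 = enone C=O, C3=C4 = enone alkene, C5 = second bridgehead, C6 = CH(3,5-dioxygenated aryl), C7 = CH(3,4-dioxygenated aryl), C8 = bridging C=O.
Cuts, in order: (i) the styryl C=C on C4, back to a C4 methyl group (vinylogous aldol, dehydration); (ii) C2–C3 and C5–C8 together; (iii) C6–C7 (homoenolate Michael addition).
Enabling feature: C1 carries both ring carbonyls (C2, C8), so it is a malonyl carbon, and C3 and C5 flank C4. The ring C1–C2–C3–C4–C5–C8 is therefore a malonyl unit clamped onto an isobutenyl group that reacts twice as a 1,3-dinucleophile: at C5, then, after ene-type shift of its double bond, at C3.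
Forward: one carbene-catalysed coupling joins the two aryl-bearing carbons and delivers the whole chain. A malonyl dichloride then closes the cyclopentanone (C5–C8) and the cyclohexenone (C2–C3) in one cationic cascade. The styryl arm is added last at the only enolisable position.
Stereochemistry: C6 and C7 (absolute and relative) come from the chiral carbene; C5 from allylic 1,3-strain in the first ring closure; C1 is a mobile malonyl centre funnelled into the only configuration that can bridge; the styryl alkene is E by thermodynamics.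

Key step: step 8

Remark: the bridged 1,3-diketone (C2 and C8 on the non-enolisable bridgehead C1) is assumed to be cleaved by hydroxide, alkoxide or amines (retro-Claisen), so every step after step 8 is run under acidic or neutral conditions.

**Step 1**
Reactants: 1 3,4-bis(benzyloxy)benzaldehyde; 2 di-tert-butyl malonate
Product: 3 di-tert-butyl 2-{[3,4-bis(benzyloxy)phenyl]methylidene}propanedioate
Conditions: piperidine (10 mol %), AcOH (10 mol %), toluene, reflux, Dean–Stark
Reagents that add atoms: none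
Why: Knoevenagel condensation of a non-enolisable aryl aldehyde with a malonate, driven by removal of water, and no stereocentre arises because the two ester groups are identical.

**Step 2**
Reactants: 4 3,5-bis(benzyloxy)benzaldehyde; 5 (triphenylphosphoranylidene)acetaldehyde
Product: 6 (2E)-3-[3,5-bis(benzyloxy)phenyl]prop-2-enal
Conditions: toluene, 80 °C
Reagents that add atoms: none
Why: Wittig reaction of a stabilised formylmethylene ylide, which should give the E-enal under thermodynamic control.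

**Step 3**
Reactants: 6 (2E)-3-[3,5-bis(benzyloxy)phenyl]prop-2-enal; 3 di-tert-butyl 2-{[3,4-bis(benzyloxy)phenyl]methylidene}propanedioate
Product: 7 1,1-di-tert-butyl 4-methyl (2R,3S)-2-[3,4-bis(benzyloxy)phenyl]-3-[3,5-bis(benzyloxy)phenyl]butane-1,1,4-tricarboxylate
Conditions: (5aR,10bS)-2-mesityl-5a,10b-dihydro-4H,6H-indeno[2,1-b][1,2,4]triazolo[4,3-d][1,4]oxazin-2-ium chloride (10 mol %; its enantiomer is used instead if the opposite sense of induction is found), DBU (15 mol %), Mg(OtBu)2 (10 mol %), MeOH (5 equiv), THF, rt, slow addition of 6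
Reagents that add atoms: methanol, CO
Why: N-heterocyclic-carbene homoenolate conjugate addition, in which the β-carbon of the enal (as the extended Breslow intermediate) adds to the magnesium-chelated alkylidene malonate and the resulting acyl azolium is methanolysed; the chiral carbene should fix the absolute configuration at C3 and the chelated transition state should place the two aryl groups syn (2R,3S), the arrangement that becomes trans on the later five-membered ring.

**Step 4**
Reactants: 7 1,1-di-tert-butyl 4-methyl (2R,3S)-2-[3,4-bis(benzyloxy)phenyl]-3-[3,5-bis(benzyloxy)phenyl]butane-1,1,4-tricarboxylate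
Product: 8 di-tert-butyl 2-{(1R,2S)-1-[3,4-bis(benzyloxy)phenyl]-2-[3,5-bis(benzyloxy)phenyl]-4-hydroxy-4-methylpentyl}propanedioate
Conditions: MeMgBr (4 equiv), THF, −20 → 0 °C; aq. NH4Cl
Reagents that add atoms: methylmagnesium bromide, C[Mg]Br
Why: Grignard double addition to the methyl ester only, because the first equivalent deprotonates the malonate and its magnesium enolate with two tert-butyl esters is inert; the stereocentres are not touched.

**Step 5**
Reactants: 8 di-tert-butyl 2-{(1R,2S)-1-[3,4-bis(benzyloxy)phenyl]-2-[3,5-bis(benzyloxy)phenyl]-4-hydroxy-4-methylpentyl}propanedioate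
Product: 9 di-tert-butyl 2-[(1R,2S)-1-(3,4-dihydroxyphenyl)-2-(3,5-dihydroxyphenyl)-4-hydroxy-4-methylpentyl]propanedioate
Conditions: H2 (1 atm), Pd/C (10 wt %), EtOAc–MeOH, rt
Reagents that add atoms: none
Why: hydrogenolysis of the four aryl benzyl ethers, which leaves the non-benzylic tertiary alcohol and the tert-butyl esters intact and frees the phenols for the change to electron-poor protecting groups.

**Step 6**
Reactants: 9 di-tert-butyl 2-[(1R,2S)-1-(3,4-dihydroxyphenyl)-2-(3,5-dihydroxyphenyl)-4-hydroxy-4-methylpentyl]propanedioate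
Product: 10 di-tert-butyl 2-[(1R,2S)-1-(3,4-diacetoxyphenyl)-2-(3,5-diacetoxyphenyl)-4-hydroxy-4-methylpentyl]propanedioate
Conditions: Ac2O (6 equiv), pyridine, rt
Reagents that add atoms: acetic anhydride, CC(=O)OC(C)=O
Why: O-acetylation of the four phenols, which are acylated far faster than the hindered tertiary alcohol in the absence of a nucleophilic catalyst, and the acetoxy groups deactivate both arenes towards the electrophiles of steps 7 and 8.

**Step 7**
Reactants: 10 di-tert-butyl 2-[(1R,2S)-1-(3,4-diacetoxyphenyl)-2-(3,5-diacetoxyphenyl)-4-hydroxy-4-methylpentyl]propanedioate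
Product: 11 2-[(1R,2S)-1-(3,4-diacetoxyphenyl)-2-(3,5-diacetoxyphenyl)-4-methylpent-3-en-1-yl]propanedioic acid
Conditions: TsOH·H2O (10 mol %), toluene, 70 °C
Reagents that add atoms: none
Why: acid-catalysed E1 dehydration of the tertiary alcohol to the more substituted alkene together with acid-catalysed cleavage of both tert-butyl esters (loss of 2-methylpropene), and any 1,1-disubstituted alkene isomer should enter step 8 through the same tertiary cation.

**Step 8**
Reactants: 11 2-[(1R,2S)-1-(3,4-diacetoxyphenyl)-2-(3,5-diacetoxyphenyl)-4-methylpent-3-en-1-yl]propanedioic acid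
Product: 15 (1S,5R,6R,7R)-7-(3,4-diacetoxyphenyl)-6-(3,5-diacetoxyphenyl)-4-methylbicyclo[3.2.1]oct-3-ene-2,8-dione, via malonyl dichloride 12 (not isolated), via isopropenyl keto acid chloride 13 (not isolated), via exocyclic methylene diketone 14 (not isolated)
Conditions: (COCl)2 (2.4 equiv), DMF (cat.), CH2Cl2, 0 °C → rt, evaporate; SnCl4 (3 equiv), CH2Cl2, −78 → 0 °C; aq. NaHCO3
Reagents that add atoms: none
Why: Proposed new method: SnCl4 ionises one of the two diastereotopic chlorocarbonyl groups of 12, the trisubstituted alkene attacks through C5 (5-exo closure of the cyclopentanone, tertiary cation at C4) and a methyl proton is lost in the ene-like manner to give the isopropenyl ketone 13; the second acyl chloride then acylates the new 1,1-disubstituted alkene at its CH2 terminus C3 (6-endo closure of the cyclohexanone across C1 and C5), and proton loss followed by acid-mediated migration of the exocyclic double bond of 14 into conjugation gives 15. The closest known reaction is the Lewis-acid-mediated intramolecular acylation of a trisubstituted alkene by an acid chloride (aliphatic Friedel–Crafts acylation, as in the cyclisation of citronelloyl chloride to isopulegone); running it twice from one malonyl dichloride, with the isobutenyl group as a 1,3-dinucleophile, is the untested part. C5 is set in the first closure by allylic 1,3-strain: the C6–H eclipses the cis-methyl group of the alkene, so the tether attacks the face that leaves the C4 unit trans to the C6 aryl group. C1 lies between a ketone and an acid chloride in 13 and epimerises freely through the enol, so both C1 epimers are funnelled into the one whose COCl is cis to the isopropenyl group, the only one that can bridge, and this places the C7 aryl group on the face of the five-membered ring that carries the C2–C4 bridge, as in the target. C6 and C7 are not touched. The step needs the alkene to outrun the arenes as nucleophile, which the four acetoxy groups should secure by deactivating both rings towards indanone and tetralone formation, and it needs acylation rather than ketene [2+2] cycloaddition, which the low temperature and the absence of base should secure.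

**Step 9**
Reactants: 15 (1S,5R,6R,7R)-7-(3,4-diacetoxyphenyl)-6-(3,5-diacetoxyphenyl)-4-methylbicyclo[3.2.1]oct-3-ene-2,8-dione; 16 3,4-diacetoxybenzaldehyde (commercially available)
Product: 19 (1S,5R,6R,7R)-7-(3,4-diacetoxyphenyl)-6-(3,5-diacetoxyphenyl)-4-[2-(3,4-diacetoxyphenyl)-2-hydroxyethyl]bicyclo[3.2.1]oct-3-ene-2,8-dione as both carbinol epimers, via trimethylsilyl dienol ether 17 (not isolated), via O-trimethylsilyl aldol adduct 18 (not isolated)
Conditions: i-Pr2NEt (1.5 equiv), TMSOTf (2.2 equiv), CH2Cl2, −78 → 0 °C; then 16, −78 °C; 1 M HCl work-up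
Reagents that add atoms: none
Why: soft enolisation can occur only at the C4 methyl group (the α′ and the other γ position are bridgeheads), giving the linear silyl dienol ether 17, which should add through its terminal CH2 to the silyl-activated aldehyde in a vinylogous Mukaiyama aldol reaction; the new carbinol centre forms as a mixture that does not matter because it is removed in step 10.

**Step 10**
Reactants: 19 (1S,5R,6R,7R)-7-(3,4-diacetoxyphenyl)-6-(3,5-diacetoxyphenyl)-4-[2-(3,4-diacetoxyphenyl)-2-hydroxyethyl]bicyclo[3.2.1]oct-3-ene-2,8-dione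
Product: 20 jezonodione, (1S,5R,6R,7R)-7-(3,4-dihydroxyphenyl)-6-(3,5-dihydroxyphenyl)-4-[(E)-2-(3,4-dihydroxyphenyl)ethenyl]bicyclo[3.2.1]oct-3-ene-2,8-dione
Conditions: HCl (about 0.5 M, from AcCl) in MeOH, 0 °C → rt, argon
Reagents that add atoms: none
Why: acid-catalysed transesterification should remove the six aryl acetates as methyl acetate, and the vinylogous β-hydroxy ketone, a 4-hydroxybenzylic alcohol once deacetylated, should dehydrate (E1 through the quinone-methide-like cation or through the dienol) to the thermodynamically favoured E-styryl dienone, both epimers converging on one alkene, while acid instead of base spares the bridged diketone.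

**Compound list**

1 | 3,4-bis(benzyloxy)benzaldehyde | O=Cc1ccc(OCc2ccccc2)c(OCc2ccccc2)c1 | starting material
2 | di-tert-butyl malonate | CC(C)(C)OC(=O)CC(=O)OC(C)(C)C | starting material
3 | di-tert-butyl 2-{[3,4-bis(benzyloxy)phenyl]methylidene}propanedioate | CC(C)(C)OC(=O)C(=Cc1ccc(OCc2ccccc2)c(OCc2ccccc2)c1)C(=O)OC(C)(C)C | intermediate
4 | 3,5-bis(benzyloxy)benzaldehyde | O=Cc1cc(OCc2ccccc2)cc(OCc2ccccc2)c1 | starting material
5 | (triphenylphosphoranylidene)acetaldehyde | O=CC=P(c1ccccc1)(c1ccccc1)c1ccccc1 | starting material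
6 | (2E)-3-[3,5-bis(benzyloxy)phenyl]prop-2-enal | O=C/C=C/c1cc(OCc2ccccc2)cc(OCc2ccccc2)c1 | intermediate
7 | 1,1-di-tert-butyl 4-methyl (2R,3S)-2-[3,4-bis(benzyloxy)phenyl]-3-[3,5-bis(benzyloxy)phenyl]butane-1,1,4-tricarboxylate | CC(C)(C)OC(=O)C(C(=O)OC(C)(C)C)[C@H](c1ccc(OCc2ccccc2)c(OCc2ccccc2)c1)[C@H](CC(=O)OC)c1cc(OCc2ccccc2)cc(OCc2ccccc2)c1 | intermediate
8 | di-tert-butyl 2-{(1R,2S)-1-[3,4-bis(benzyloxy)phenyl]-2-[3,5-bis(benzyloxy)phenyl]-4-hydroxy-4-methylpentyl}propanedioate | CC(C)(C)OC(=O)C(C(=O)OC(C)(C)C)[C@H](c1ccc(OCc2ccccc2)c(OCc2ccccc2)c1)[C@H](CC(C)(C)O)c1cc(OCc2ccccc2)cc(OCc2ccccc2)c1 | intermediate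
9 | di-tert-butyl 2-[(1R,2S)-1-(3,4-dihydroxyphenyl)-2-(3,5-dihydroxyphenyl)-4-hydroxy-4-methylpentyl]propanedioate | CC(C)(C)OC(=O)C(C(=O)OC(C)(C)C)[C@H](c1ccc(O)c(O)c1)[C@H](CC(C)(C)O)c1cc(O)cc(O)c1 | intermediate
10 | di-tert-butyl 2-[(1R,2S)-1-(3,4-diacetoxyphenyl)-2-(3,5-diacetoxyphenyl)-4-hydroxy-4-methylpentyl]propanedioate | CC(C)(C)OC(=O)C(C(=O)OC(C)(C)C)[C@H](c1ccc(OC(C)=O)c(OC(C)=O)c1)[C@H](CC(C)(C)O)c1cc(OC(C)=O)cc(OC(C)=O)c1 | intermediate
11 | 2-[(1R,2S)-1-(3,4-diacetoxyphenyl)-2-(3,5-diacetoxyphenyl)-4-methylpent-3-en-1-yl]propanedioic acid | OC(=O)C(C(=O)O)[C@H](c1ccc(OC(C)=O)c(OC(C)=O)c1)[C@H](C=C(C)C)c1cc(OC(C)=O)cc(OC(C)=O)c1 | intermediate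
12 | 2-[(1R,2S)-1-(3,4-diacetoxyphenyl)-2-(3,5-diacetoxyphenyl)-4-methylpent-3-en-1-yl]propanedioyl dichloride | ClC(=O)C(C(Cl)=O)[C@H](c1ccc(OC(C)=O)c(OC(C)=O)c1)[C@H](C=C(C)C)c1cc(OC(C)=O)cc(OC(C)=O)c1 | intermediate (not isolated)
13 | (3R,4R,5R)-5-(3,4-diacetoxyphenyl)-4-(3,5-diacetoxyphenyl)-2-oxo-3-(prop-1-en-2-yl)cyclopentane-1-carbonyl chloride, C1 epimers interconverting | C=C(C)[C@@H]1C(=O)C(C(Cl)=O)[C@H](c2ccc(OC(C)=O)c(OC(C)=O)c2)[C@H]1c3cc(OC(C)=O)cc(OC(C)=O)c3 | intermediate (not isolated)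
14 | (1S,5R,6R,7R)-7-(3,4-diacetoxyphenyl)-6-(3,5-diacetoxyphenyl)-4-methylidenebicyclo[3.2.1]octane-2,8-dione | O=C1CC(=C)[C@@H]2C(=O)[C@H]1[C@H](c1ccc(OC(C)=O)c(OC(C)=O)c1)[C@H]2c1cc(OC(C)=O)cc(OC(C)=O)c1 | intermediate (not isolated)
15 | (1S,5R,6R,7R)-7-(3,4-diacetoxyphenyl)-6-(3,5-diacetoxyphenyl)-4-methylbicyclo[3.2.1]oct-3-ene-2,8-dione | O=C1C=C(C)[C@@H]2C(=O)[C@H]1[C@H](c1ccc(OC(C)=O)c(OC(C)=O)c1)[C@H]2c1cc(OC(C)=O)cc(OC(C)=O)c1 | intermediate
16 | 3,4-diacetoxybenzaldehyde | CC(=O)Oc1ccc(C=O)cc1OC(C)=O | starting material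
17 | (1S,5R,6R,7R)-7-(3,4-diacetoxyphenyl)-6-(3,5-diacetoxyphenyl)-4-methylidene-2-[(trimethylsilyl)oxy]bicyclo[3.2.1]oct-2-en-8-one | C[Si](C)(C)OC1=CC(=C)[C@@H]2C(=O)[C@H]1[C@H](c1ccc(OC(C)=O)c(OC(C)=O)c1)[C@H]2c1cc(OC(C)=O)cc(OC(C)=O)c1 | intermediate (not isolated)
18 | O-trimethylsilyl ether of 19, both carbinol epimers | O=C1C=C(CC(O[Si](C)(C)C)c3ccc(OC(C)=O)c(OC(C)=O)c3)[C@@H]2C(=O)[C@H]1[C@H](c1ccc(OC(C)=O)c(OC(C)=O)c1)[C@H]2c1cc(OC(C)=O)cc(OC(C)=O)c1 | intermediate (not isolated)
19 | (1S,5R,6R,7R)-7-(3,4-diacetoxyphenyl)-6-(3,5-diacetoxyphenyl)-4-[2-(3,4-diacetoxyphenyl)-2-hydroxyethyl]bicyclo[3.2.1]oct-3-ene-2,8-dione, both carbinol epimers | O=C1C=C(CC(O)c3ccc(OC(C)=O)c(OC(C)=O)c3)[C@@H]2C(=O)[C@H]1[C@H](c1ccc(OC(C)=O)c(OC(C)=O)c1)[C@H]2c1cc(OC(C)=O)cc(OC(C)=O)c1 | intermediate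
20 | jezonodione, (1S,5R,6R,7R)-7-(3,4-dihydroxyphenyl)-6-(3,5-dihydroxyphenyl)-4-[(E)-2-(3,4-dihydroxyphenyl)ethenyl]bicyclo[3.2.1]oct-3-ene-2,8-dione | O=C1C=C(/C=C/c2ccc(O)c(O)c2)[C@@H]2C(=O)[C@H]1[C@H](c1ccc(O)c(O)c1)[C@H]2c1cc(O)cc(O)c1 | target

**Totals and risks**

Total step count: 10. Longest linear sequence: 9 steps (step 1 or 2, then steps 3 to 10).

Steps most likely to fail:

1. Step 8. What may go wrong: acylation of the aryl rings instead of the alkene, loss of HCl to a ketene followed by [2+2] cycloaddition, or arrest after the first ring closure with drift of the alkene into conjugation and loss of the C5 configuration. Fallback, setting out from 11 and returning at 15: thermal decarboxylation (xylene, 140 °C) would give (3S,4S)-3-(3,4-diacetoxyphenyl)-4-(3,5-diacetoxyphenyl)-6-methylhept-5-enoic acid F1. Oxalyl chloride would convert it to (3S,4S)-3-(3,4-diacetoxyphenyl)-4-(3,5-diacetoxyphenyl)-6-methylhept-5-enoyl chloride F2. SnCl4 at −78 °C would then effect the single, precedented intramolecular alkene acylation to (2R,3R,4S)-4-(3,4-diacetoxyphenyl)-3-(3,5-diacetoxyphenyl)-2-(prop-1-en-2-yl)cyclopentan-1-one F3, which forms the C5–C8 bond. A titanium enolate made on the unsubstituted α-carbon (TiCl4, i-Pr2NEt, −78 °C) would add to acrolein to give (2R,3R,4R)-4-(3,4-diacetoxyphenyl)-3-(3,5-diacetoxyphenyl)-5-(1-hydroxyprop-2-en-1-yl)-2-(prop-1-en-2-yl)cyclopentan-1-one F4. Dess–Martin periodinane would oxidise it to (2R,3R,4R)-4-(3,4-diacetoxyphenyl)-3-(3,5-diacetoxyphenyl)-5-(prop-2-enoyl)-2-(prop-1-en-2-yl)cyclopentan-1-one F5, whose C5 centre is enolisable and so supplies the cis isomer. Ring-closing metathesis between the acryloyl and isopropenyl groups (second-generation Hoveyda–Grubbs catalyst, RuCl2(H2IMes)(=CH-2-(i-PrO)C6H4), toluene, 80 °C) would close the cyclohexenone and give 15.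

2. Step 3. What may go wrong: slow addition of the homoenolate to a hindered, electron-rich alkylidene malonate, self-condensation of the enal, or poor control of the relative configuration of the two aryl-bearing carbons. Fallback, setting out from 1 and 2 and returning at 7: vinylmagnesium bromide would add to 1 to give racemic 1-[3,4-bis(benzyloxy)phenyl]prop-2-en-1-ol F6, and methyl chloroformate with pyridine would give 1-[3,4-bis(benzyloxy)phenyl]prop-2-en-1-yl methyl carbonate F7. Molybdenum-catalysed asymmetric allylic alkylation with the sodium salt of 2 (Mo(CO)3(C7H8), trans-N,N′-cyclohexane-1,2-diylbis(pyridine-2-carboxamide) of the enantiomeric series required for the (1R) product) would give the branched product di-tert-butyl 2-{(1R)-1-[3,4-bis(benzyloxy)phenyl]prop-2-en-1-yl}propanedioate F8. Cross-metathesis with methyl acrylate (second-generation Grubbs catalyst, RuCl2(H2IMes)(PCy3)(=CHPh)) would give 1,1-di-tert-butyl 4-methyl (2R,3E)-2-[3,4-bis(benzyloxy)phenyl]but-3-ene-1,1,4-tricarboxylate F9. Rhodium-catalysed asymmetric conjugate addition of 3,5-bis(benzyloxy)phenylboronic acid ([RhCl(C2H4)2]2, chiral 2,5-diphenylbicyclo[2.2.2]octa-2,5-diene ligand, aq. KOH, dioxane) would then set the second aryl-bearing centre under catalyst control and give 7.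

3. Step 10. What may go wrong: acid-induced oligomerisation of the free polyphenolic dienone, conjugate addition of methanol, or incomplete transesterification. Fallback, setting out from 19 and returning at 20: neutral dehydration with Burgess reagent (benzene, 50 °C) would give the hexaacetate (1S,5R,6R,7R)-7-(3,4-diacetoxyphenyl)-6-(3,5-diacetoxyphenyl)-4-[(E)-2-(3,4-diacetoxyphenyl)ethenyl]bicyclo[3.2.1]oct-3-ene-2,8-dione F10. Enzymatic deacetylation (immobilised Candida antarctica lipase B, n-butanol, tert-butyl methyl ether–THF, 40 °C) would then release the six phenols without acid or base and give 20.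

**Further compounds**

F1 | step 8 | (3S,4S)-3-(3,4-diacetoxyphenyl)-4-(3,5-diacetoxyphenyl)-6-methylhept-5-enoic acid | OC(=O)C[C@H](c1ccc(OC(C)=O)c(OC(C)=O)c1)[C@H](C=C(C)C)c1cc(OC(C)=O)cc(OC(C)=O)c1
F2 | step 8 | (3S,4S)-3-(3,4-diacetoxyphenyl)-4-(3,5-diacetoxyphenyl)-6-methylhept-5-enoyl chloride | ClC(=O)C[C@H](c1ccc(OC(C)=O)c(OC(C)=O)c1)[C@H](C=C(C)C)c1cc(OC(C)=O)cc(OC(C)=O)c1
F3 | step 8 | (2R,3R,4S)-4-(3,4-diacetoxyphenyl)-3-(3,5-diacetoxyphenyl)-2-(prop-1-en-2-yl)cyclopentan-1-one | C=C(C)[C@@H]1C(=O)C[C@H](c2ccc(OC(C)=O)c(OC(C)=O)c2)[C@H]1c3cc(OC(C)=O)cc(OC(C)=O)c3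
F4 | step 8 | (2R,3R,4R)-4-(3,4-diacetoxyphenyl)-3-(3,5-diacetoxyphenyl)-5-(1-hydroxyprop-2-en-1-yl)-2-(prop-1-en-2-yl)cyclopentan-1-one, epimers at C5 and at the carbinol | C=C(C)[C@@H]1C(=O)C(C(O)C=C)[C@H](c2ccc(OC(C)=O)c(OC(C)=O)c2)[C@H]1c3cc(OC(C)=O)cc(OC(C)=O)c3
F5 | step 8 | (2R,3R,4R)-4-(3,4-diacetoxyphenyl)-3-(3,5-diacetoxyphenyl)-5-(prop-2-enoyl)-2-(prop-1-en-2-yl)cyclopentan-1-one, C5 epimers and enol | C=C(C)[C@@H]1C(=O)C(C(=O)C=C)[C@H](c2ccc(OC(C)=O)c(OC(C)=O)c2)[C@H]1c3cc(OC(C)=O)cc(OC(C)=O)c3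
F6 | step 3 | 1-[3,4-bis(benzyloxy)phenyl]prop-2-en-1-ol, racemic | C=CC(O)c1ccc(OCc2ccccc2)c(OCc2ccccc2)c1
F7 | step 3 | 1-[3,4-bis(benzyloxy)phenyl]prop-2-en-1-yl methyl carbonate, racemic | C=CC(OC(=O)OC)c1ccc(OCc2ccccc2)c(OCc2ccccc2)c1
F8 | step 3 | di-tert-butyl 2-{(1R)-1-[3,4-bis(benzyloxy)phenyl]prop-2-en-1-yl}propanedioate | CC(C)(C)OC(=O)C(C(=O)OC(C)(C)C)[C@H](c1ccc(OCc2ccccc2)c(OCc2ccccc2)c1)C=C
F9 | step 3 | 1,1-di-tert-butyl 4-methyl (2R,3E)-2-[3,4-bis(benzyloxy)phenyl]but-3-ene-1,1,4-tricarboxylate | CC(C)(C)OC(=O)C(C(=O)OC(C)(C)C)[C@H](c1ccc(OCc2ccccc2)c(OCc2ccccc2)c1)/C=C/C(=O)OC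
F10 | step 10 | (1S,5R,6R,7R)-7-(3,4-diacetoxyphenyl)-6-(3,5-diacetoxyphenyl)-4-[(E)-2-(3,4-diacetoxyphenyl)ethenyl]bicyclo[3.2.1]oct-3-ene-2,8-dione | O=C1C=C(/C=C/c3ccc(OC(C)=O)c(OC(C)=O)c3)[C@@H]2C(=O)[C@H]1[C@H](c1ccc(OC(C)=O)c(OC(C)=O)c1)[C@H]2c1cc(OC(C)=O)cc(OC(C)=O)c1
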